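**Retrosynthetic overview**

1. The target is reached by benzyl hydrogenolysis, anti opening of an 8,9-epoxide by water at C8, acylation of the C6 hydroxyl and hydroxyl-directed epoxidation of a C8=C9 alkene.
2. Ring B is formed second, by ring-closing metathesis across C8=C9. The C6 carbinol comes from reagent-controlled 2-methylallylboration of a C6 aldehyde, and the allyl arm from the C9 aldehyde.
3. The C4 isopropyl carbinol comes from organocerium addition to the C4 ketone anti to the C5 substituent. C5 is fixed relative to C1 by a catalyst-controlled dynamic kinetic hydrogenation of the β-keto ester.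
4. Ring A is formed first, through the C1–C5 bond, by dirhodium carbenoid insertion into the tertiary C1–H bond. The route rests on this feature: quaternary C1 with its methyl, the C10–C9(O) arm and the C2–C3–C4 chain is the carbon skeleton of (S)-citronellol, whose stereocentre becomes C1 with retention.
5. The diazo keto ester comes from (S)-citronellol by silylation, ozonolysis (C4 aldehyde), SnCl2-catalysed homologation with methyl diazoacetate and diazo transfer.

Key step: step 5

Numbering used throughout: C1 = methyl-bearing ring-fusion carbon, C2 and C3 = ring A CH2, C4 = isopropyl carbinol, C5 = ring-fusion CH, C6 = acyloxy CH, C7 = CH2, C8 = methyl carbinol, C9 = CHOH, C10 = CH2; ring A = C1 to C5, ring B = C1, C5 to C10.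

Remarks on the chemistry:
- β-Keto ester 8 is an equilibrating set of C5 epimers and enol. It is drawn as the (5R) epimer, no selectivity at C5 is claimed for step 5, and step 6 funnels the mixture.
- The 4-hydroxybenzoyl group is introduced as commercially available 4-(benzyloxy)benzoyl chloride, so the phenol is freed in the last step.

**Route**

Step 1
Reactants: 1 (S)-citronellol
Product: 2 tert-butyl{[(3S)-3,7-dimethyloct-6-en-1-yl]oxy}dimethylsilane
Conditions: TBSCl, imidazole, CH2Cl2, 0 °C → rt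
Reagents that add atoms: tert-butyldimethylsilyl chloride, CC(C)(C)[Si](C)(C)Cl
Why: Imidazole-promoted silylation of the primary alcohol (silyl ether formation) should be clean and leaves the stereocentre untouched.

Step 2
Reactants: 2 tert-butyl{[(3S)-3,7-dimethyloct-6-en-1-yl]oxy}dimethylsilane
Product: 4 (4S)-6-[(tert-butyldimethylsilyl)oxy]-4-methylhexanal, via secondary ozonide 3 (not isolated)
Conditions: O3, CH2Cl2, −78 °C; then PPh3, −78 °C → rt
Reagents that add atoms: ozone, [O-][O+]=O
Why: Ozonolysis with reductive work-up cleaves the trisubstituted alkene to the aldehyde that will be C4 and to acetone, and the silyl ether and the remote stereocentre are inert.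

Step 3
Reactants: 4 (4S)-6-[(tert-butyldimethylsilyl)oxy]-4-methylhexanal; 5 methyl diazoacetate
Product: 6 methyl (6S)-8-[(tert-butyldimethylsilyl)oxy]-6-methyl-3-oxooctanoate
Conditions: SnCl2 (10 mol%), CH2Cl2, rt
Reagents that add atoms: none
Why: Roskamp homologation, in which the tin-activated aldehyde takes up the diazo ester and a 1,2-hydride shift with loss of N2 gives the β-keto ester under conditions mild enough for the silyl ether.

Step 4
Reactants: 6 methyl (6S)-8-[(tert-butyldimethylsilyl)oxy]-6-methyl-3-oxooctanoate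
Product: 7 methyl (6S)-8-[(tert-butyldimethylsilyl)oxy]-2-diazo-6-methyl-3-oxooctanoate
Conditions: 4-acetamidobenzenesulfonyl azide, Et3N, MeCN, 0 °C → rt
Reagents that add atoms: 4-acetamidobenzenesulfonyl azide, CC(=O)Nc1ccc(cc1)S(=O)(=O)N=[N+]=[N-]
Why: Regitz diazo transfer to the doubly activated methylene of a β-keto ester is a standard, high-yielding operation.

Step 5
Reactants: 7 methyl (6S)-8-[(tert-butyldimethylsilyl)oxy]-2-diazo-6-methyl-3-oxooctanoate
Product: 8 methyl (1R,2R)-2-[2-[(tert-butyldimethylsilyl)oxy]ethyl]-2-methyl-5-oxocyclopentane-1-carboxylate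
Conditions: Rh2(OAc)4 (1 mol%), CH2Cl2, rt, slow addition of 7 at high dilution
Reagents that add atoms: none
Why: Dirhodium tetraacetate takes N2 from the diazo group to give an electrophilic rhodium carbenoid at C5, which inserts into the tertiary C1–H bond in a concerted, three-centre, hydride-transfer-like transition state; the closest known reaction type is the dirhodium-catalysed intramolecular 1,5 C–H insertion of α-diazo-β-keto esters to 2-alkoxycarbonylcyclopentanones. Ring A closes by formation of the C1–C5 bond in the 1,5 mode, through a chair-like array C5–C4–C3–C2–C1–H that leads to the five-membered ring. C1 becomes quaternary with retention, because the new C–C bond takes the place of the C–H bond on the same face, so its configuration is that of (S)-citronellol; C5 is also formed but is an enolisable β-keto ester centre, is not controlled here and is settled in step 6. The step needs 1,5 site selectivity, and the substrate secures it: C1–H is the only C–H bond that leads to a five-membered ring, it is tertiary and electron-rich, the carbenoid carbon has no β-hydrogen for a 1,2-shift, the alkene was removed in step 2 so cyclopropanation is excluded, and the C–H bonds next to the silyl ether oxygen stand in a 1,7 relationship. Slow addition at high dilution should suppress carbene dimerisation.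

Step 6
Reactants: 8 methyl (1R,2R)-2-[2-[(tert-butyldimethylsilyl)oxy]ethyl]-2-methyl-5-oxocyclopentane-1-carboxylate
Product: 9 methyl (1R,2R,5R)-2-[2-[(tert-butyldimethylsilyl)oxy]ethyl]-5-hydroxy-2-methylcyclopentane-1-carboxylate
Conditions: [RuCl(C6H6)((R)-BINAP)]Cl (1 mol%), H2 (100 atm), CH2Cl2, 50 °C
Reagents that add atoms: none
Why: Noyori asymmetric hydrogenation of a cyclic β-keto ester with dynamic kinetic resolution: C5 epimerises through the enol faster than the ketone is reduced, the (R)-BINAP ruthenium chelate should accept only the (5R) epimer and deliver hydride to C4 from the face of the ester, giving the trans (4R,5R) hydroxy ester, so C5 is fixed relative to C1 by the catalyst and not by the weak steric difference between the C1 methyl and the C1 side chain.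

Step 7
Reactants: 9 methyl (1R,2R,5R)-2-[2-[(tert-butyldimethylsilyl)oxy]ethyl]-5-hydroxy-2-methylcyclopentane-1-carboxylate
Product: 10 (1R,2S,3R)-3-[2-[(tert-butyldimethylsilyl)oxy]ethyl]-2-(hydroxymethyl)-3-methylcyclopentan-1-ol
Conditions: LiAlH4, THF, 0 °C
Reagents that add atoms: none
Why: Hydride reduction of the ester to the primary alcohol C6; C5 is no longer acidic once the ketone is gone, and the silyl ether survives at 0 °C.

Step 8
Reactants: 10 (1R,2S,3R)-3-[2-[(tert-butyldimethylsilyl)oxy]ethyl]-2-(hydroxymethyl)-3-methylcyclopentan-1-ol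
Product: 11 (1R,2S,3R)-3-[2-[(tert-butyldimethylsilyl)oxy]ethyl]-2-[[(tert-butyldiphenylsilyl)oxy]methyl]-3-methylcyclopentan-1-ol
Conditions: TBDPSCl (1.05 equiv), imidazole, CH2Cl2, 0 °C
Reagents that add atoms: tert-butyldiphenylsilyl chloride, CC(C)(C)[Si](Cl)(c1ccccc1)c1ccccc1
Why: Selective silylation; the bulky chlorosilane should react at the primary C6 hydroxyl and leave the secondary ring hydroxyl free for oxidation.

Step 9
Reactants: 11 (1R,2S,3R)-3-[2-[(tert-butyldimethylsilyl)oxy]ethyl]-2-[[(tert-butyldiphenylsilyl)oxy]methyl]-3-methylcyclopentan-1-ol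
Product: 12 (2S,3R)-3-[2-[(tert-butyldimethylsilyl)oxy]ethyl]-2-[[(tert-butyldiphenylsilyl)oxy]methyl]-3-methylcyclopentan-1-one
Conditions: Dess–Martin periodinane, CH2Cl2, rt
Reagents that add atoms: none
Why: Dess–Martin oxidation restores the C4 ketone under neutral conditions, so the β-silyloxy ketone should neither epimerise at C5 nor eliminate.

Step 10
Reactants: 12 (2S,3R)-3-[2-[(tert-butyldimethylsilyl)oxy]ethyl]-2-[[(tert-butyldiphenylsilyl)oxy]methyl]-3-methylcyclopentan-1-one
Product: 13 (1R,2S,3R)-3-[2-[(tert-butyldimethylsilyl)oxy]ethyl]-2-[[(tert-butyldiphenylsilyl)oxy]methyl]-3-methyl-1-(propan-2-yl)cyclopentan-1-ol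
Conditions: iPrMgCl, CeCl3, THF, −78 °C → 0 °C
Reagents that add atoms: isopropylmagnesium chloride, CC(C)[Mg]Cl
Why: Organocerium 1,2-addition (the cerium reagent is made in the flask) suppresses enolisation, β-elimination of the silyloxy group and β-hydride reduction; the nucleophile should enter C4 anti to the adjacent C5 silyloxymethyl group, which places the C4 hydroxyl cis to C6 (4R).

Step 11
Reactants: 13 (1R,2S,3R)-3-[2-[(tert-butyldimethylsilyl)oxy]ethyl]-2-[[(tert-butyldiphenylsilyl)oxy]methyl]-3-methyl-1-(propan-2-yl)cyclopentan-1-ol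
Product: 14 (1R,2S,3R)-2-[[(tert-butyldiphenylsilyl)oxy]methyl]-3-(2-hydroxyethyl)-3-methyl-1-(propan-2-yl)cyclopentan-1-ol
Conditions: PPTS (cat.), MeOH, rt
Reagents that add atoms: none
Why: Acid-catalysed methanolysis removes a primary tert-butyldimethylsilyl ether much faster than a tert-butyldiphenylsilyl ether, which frees only the C9 hydroxyl.

Step 12
Reactants: 14 (1R,2S,3R)-2-[[(tert-butyldiphenylsilyl)oxy]methyl]-3-(2-hydroxyethyl)-3-methyl-1-(propan-2-yl)cyclopentan-1-ol
Product: 15 2-[(1R,2S,3R)-2-[[(tert-butyldiphenylsilyl)oxy]methyl]-3-hydroxy-1-methyl-3-(propan-2-yl)cyclopentyl]acetaldehyde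
Conditions: Dess–Martin periodinane, CH2Cl2, rt
Reagents that add atoms: none
Why: Dess–Martin oxidation of the primary alcohol to the C9 aldehyde; the tertiary C4 hydroxyl cannot be oxidised and lies on the ring face opposite to the aldehyde arm, so no lactol can form.

Step 13
Reactants: 15 2-[(1R,2S,3R)-2-[[(tert-butyldiphenylsilyl)oxy]methyl]-3-hydroxy-1-methyl-3-(propan-2-yl)cyclopentyl]acetaldehyde
Product: 16 (1R,2S,3R)-2-[[(tert-butyldiphenylsilyl)oxy]methyl]-3-methyl-1-(propan-2-yl)-3-(prop-2-en-1-yl)cyclopentan-1-ol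
Conditions: Ph3PCH3Br, KOtBu (excess), THF, 0 °C → rt
Reagents that add atoms: methyltriphenylphosphonium bromide, C[P+](c1ccccc1)(c1ccccc1)c1ccccc1.[Br-]
Why: Wittig methylenation turns the C9 aldehyde into the terminal alkene needed for metathesis; excess ylide covers the free tertiary hydroxyl.

Step 14
Reactants: 16 (1R,2S,3R)-2-[[(tert-butyldiphenylsilyl)oxy]methyl]-3-methyl-1-(propan-2-yl)-3-(prop-2-en-1-yl)cyclopentan-1-ol
Product: 17 (1R,2S,3R)-2-(hydroxymethyl)-3-methyl-1-(propan-2-yl)-3-(prop-2-en-1-yl)cyclopentan-1-ol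
Conditions: TBAF, THF, rt
Reagents that add atoms: none
Why: Fluoride desilylation frees the primary C6 hydroxyl; nothing else in the molecule responds to fluoride.

Step 15
Reactants: 17 (1R,2S,3R)-2-(hydroxymethyl)-3-methyl-1-(propan-2-yl)-3-(prop-2-en-1-yl)cyclopentan-1-ol
Product: 18 (1R,2R,5R)-2-hydroxy-5-methyl-2-(propan-2-yl)-5-(prop-2-en-1-yl)cyclopentane-1-carbaldehyde
Conditions: TEMPO (cat.), PhI(OAc)2, CH2Cl2, rt
Reagents that add atoms: none
Why: Nitroxyl-catalysed oxidation converts the primary alcohol to the aldehyde under near-neutral conditions, so the β-hydroxy aldehyde should not undergo retro-aldol cleavage, dehydration or epimerisation at C5 (which is flanked by two quaternary carbons); it is used at once.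

Step 16
Reactants: 18 (1R,2R,5R)-2-hydroxy-5-methyl-2-(propan-2-yl)-5-(prop-2-en-1-yl)cyclopentane-1-carbaldehyde
Product: 20 (1R,2S,3R)-2-[(1S)-1-hydroxy-3-methylbut-3-en-1-yl]-3-methyl-1-(propan-2-yl)-3-(prop-2-en-1-yl)cyclopentan-1-ol, via borinate ester 19 (not isolated)
Conditions: (−)-Ipc2BOMe, 2-methylallylmagnesium chloride, Et2O, 0 °C; then 18, −78 °C → rt; then NaOH, H2O2, 0 °C → rt
Reagents that add atoms: (−)-B-(2-methylallyl)diisopinocampheylborane (made in the flask from 2-methylallylmagnesium chloride, CC(=C)C[Mg]Cl), CC(=C)CB([C@@H]1C[C@@H]2C[C@H]([C@H]1C)C2(C)C)[C@@H]1C[C@@H]2C[C@H]([C@H]1C)C2(C)C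
Why: Brown allylboration: the reagent derived from (+)-α-pinene transfers the 2-methylallyl group through a chair six-membered transition state to the Si face of the aldehyde under reagent control, which should set C6 as (S), and the borinate is then cleaved oxidatively; an excess of reagent covers any loss to the free tertiary hydroxyl.

Step 17
Reactants: 20 (1R,2S,3R)-2-[(1S)-1-hydroxy-3-methylbut-3-en-1-yl]-3-methyl-1-(propan-2-yl)-3-(prop-2-en-1-yl)cyclopentan-1-ol
Product: 21 (3R,3aS,4S,8aR)-6,8a-dimethyl-3-(propan-2-yl)-1,2,3,3a,4,5,8,8a-octahydroazulene-3,4-diol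
Conditions: second-generation Grubbs catalyst, RuCl2(=CHPh)(H2IMes)(PCy3) (5 mol%), CH2Cl2 (0.005 M), 40 °C
Reagents that add atoms: none
Why: Ring-closing olefin metathesis between the allyl group on C1 and the 1,1-disubstituted alkene forms the trisubstituted C8=C9 double bond and closes ring B as a seven-membered ring; the trans arrangement of the two chains on ring A, set in steps 5 and 6, makes the ring fusion trans, and loss of ethylene drives the reaction.

Step 18
Reactants: 21 (3R,3aS,4S,8aR)-6,8a-dimethyl-3-(propan-2-yl)-1,2,3,3a,4,5,8,8a-octahydroazulene-3,4-diol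
Product: 22 (1R,4R,5S,6S,8R,9S)-8,9-epoxydaucane-4,6-diol (the 8,9-epoxide of 21 with the epoxide oxygen cis to the C6 hydroxyl; descriptors in the C1 to C10 numbering)
Conditions: VO(acac)2 (5 mol%), tBuOOH, CH2Cl2, 0 °C → rt
Reagents that add atoms: tert-butyl hydroperoxide, CC(C)(C)OO
Why: Hydroxyl-directed epoxidation: the vanadium alkoxide of the homoallylic C6 hydroxyl should deliver the peroxide oxygen to the alkene face on which that hydroxyl lies, which is also the face remote from the C1 methyl, giving the (8R,9S) epoxide.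

Step 19
Reactants: 22 (1R,4R,5S,6S,8R,9S)-8,9-epoxydaucane-4,6-diol; 23 4-(benzyloxy)benzoyl chloride
Product: 24 (1R,4R,5S,6S,8R,9S)-8,9-epoxy-4-hydroxydaucan-6-yl 4-(benzyloxy)benzoate
Conditions: Et3N, DMAP (cat.), CH2Cl2, 0 °C → rt
Reagents that add atoms: none
Why: DMAP-catalysed acylation of the only secondary hydroxyl; the tertiary C4 hydroxyl should not react and the epoxide is stable to the basic medium.

Step 20
Reactants: 24 (1R,4R,5S,6S,8R,9S)-8,9-epoxy-4-hydroxydaucan-6-yl 4-(benzyloxy)benzoate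
Product: 25 (3R,3aS,4S,6S,7S,8aR)-3,6,7-trihydroxy-6,8a-dimethyl-3-(propan-2-yl)decahydroazulen-4-yl 4-(benzyloxy)benzoate
Conditions: HClO4 (cat.), THF/H2O, 0 °C
Reagents that add atoms: water, O
Why: Acid-catalysed epoxide hydrolysis: water should open the protonated epoxide at the tertiary carbon C8 anti to the departing oxygen (inversion at C8, C9–O bond untouched), which gives the trans 8,9-diol with the (8S,9S) configuration of the target.

Step 21
Reactants: 25 (3R,3aS,4S,6S,7S,8aR)-3,6,7-trihydroxy-6,8a-dimethyl-3-(propan-2-yl)decahydroazulen-4-yl 4-(benzyloxy)benzoate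
Product: 26 (3R,3aS,4S,6S,7S,8aR)-3,6,7-trihydroxy-6,8a-dimethyl-3-(propan-2-yl)decahydroazulen-4-yl 4-hydroxybenzoate (CNP0197754.1)
Conditions: H2 (1 atm), Pd/C, EtOAc, rt
Reagents that add atoms: none
Why: Hydrogenolysis of the benzyl aryl ether frees the phenol; no alkene remains and the ester and the alcohols are inert.

**Compound list**

1 | (S)-citronellol, (3S)-3,7-dimethyloct-6-en-1-ol | CC(C)=CCC[C@H](C)CCO | starting material
2 | tert-butyl{[(3S)-3,7-dimethyloct-6-en-1-yl]oxy}dimethylsilane | CC(C)=CCC[C@H](C)CCO[Si](C)(C)C(C)(C)C | intermediate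
3 | 3-[(3S)-5-[(tert-butyldimethylsilyl)oxy]-3-methylpentyl]-5,5-dimethyl-1,2,4-trioxolane (secondary ozonide, both configurations at the ring CH) | CC1(C)OOC(CC[C@H](C)CCO[Si](C)(C)C(C)(C)C)O1 | intermediate
4 | (4S)-6-[(tert-butyldimethylsilyl)oxy]-4-methylhexanal | O=CCC[C@H](C)CCO[Si](C)(C)C(C)(C)C | intermediate
5 | methyl diazoacetate | COC(=O)C=[N+]=[N-] | starting material
6 | methyl (6S)-8-[(tert-butyldimethylsilyl)oxy]-6-methyl-3-oxooctanoate | COC(=O)CC(=O)CC[C@H](C)CCO[Si](C)(C)C(C)(C)C | intermediate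
7 | methyl (6S)-8-[(tert-butyldimethylsilyl)oxy]-2-diazo-6-methyl-3-oxooctanoate | COC(=O)C(=[N+]=[N-])C(=O)CC[C@H](C)CCO[Si](C)(C)C(C)(C)C | intermediate
8 | methyl (1R,2R)-2-[2-[(tert-butyldimethylsilyl)oxy]ethyl]-2-methyl-5-oxocyclopentane-1-carboxylate | COC(=O)[C@H]1C(=O)CC[C@]1(C)CCO[Si](C)(C)C(C)(C)C | intermediate
9 | methyl (1R,2R,5R)-2-[2-[(tert-butyldimethylsilyl)oxy]ethyl]-5-hydroxy-2-methylcyclopentane-1-carboxylate | COC(=O)[C@H]1[C@H](O)CC[C@]1(C)CCO[Si](C)(C)C(C)(C)C | intermediate
10 | (1R,2S,3R)-3-[2-[(tert-butyldimethylsilyl)oxy]ethyl]-2-(hydroxymethyl)-3-methylcyclopentan-1-ol | OC[C@H]1[C@H](O)CC[C@]1(C)CCO[Si](C)(C)C(C)(C)C | intermediate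
11 | (1R,2S,3R)-3-[2-[(tert-butyldimethylsilyl)oxy]ethyl]-2-[[(tert-butyldiphenylsilyl)oxy]methyl]-3-methylcyclopentan-1-ol | CC(C)(C)[Si](c1ccccc1)(c1ccccc1)OC[C@H]1[C@H](O)CC[C@]1(C)CCO[Si](C)(C)C(C)(C)C | intermediate
12 | (2S,3R)-3-[2-[(tert-butyldimethylsilyl)oxy]ethyl]-2-[[(tert-butyldiphenylsilyl)oxy]methyl]-3-methylcyclopentan-1-one | CC(C)(C)[Si](c1ccccc1)(c1ccccc1)OC[C@H]1C(=O)CC[C@]1(C)CCO[Si](C)(C)C(C)(C)C | intermediate
13 | (1R,2S,3R)-3-[2-[(tert-butyldimethylsilyl)oxy]ethyl]-2-[[(tert-butyldiphenylsilyl)oxy]methyl]-3-methyl-1-(propan-2-yl)cyclopentan-1-ol | CC(C)[C@]1(O)CC[C@](C)(CCO[Si](C)(C)C(C)(C)C)[C@H]1CO[Si](c1ccccc1)(c1ccccc1)C(C)(C)C | intermediate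
14 | (1R,2S,3R)-2-[[(tert-butyldiphenylsilyl)oxy]methyl]-3-(2-hydroxyethyl)-3-methyl-1-(propan-2-yl)cyclopentan-1-ol | CC(C)[C@]1(O)CC[C@](C)(CCO)[C@H]1CO[Si](c1ccccc1)(c1ccccc1)C(C)(C)C | intermediate
15 | 2-[(1R,2S,3R)-2-[[(tert-butyldiphenylsilyl)oxy]methyl]-3-hydroxy-1-methyl-3-(propan-2-yl)cyclopentyl]acetaldehyde | CC(C)[C@]1(O)CC[C@](C)(CC=O)[C@H]1CO[Si](c1ccccc1)(c1ccccc1)C(C)(C)C | intermediate
16 | (1R,2S,3R)-2-[[(tert-butyldiphenylsilyl)oxy]methyl]-3-methyl-1-(propan-2-yl)-3-(prop-2-en-1-yl)cyclopentan-1-ol | CC(C)[C@]1(O)CC[C@](C)(CC=C)[C@H]1CO[Si](c1ccccc1)(c1ccccc1)C(C)(C)C | intermediate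
17 | (1R,2S,3R)-2-(hydroxymethyl)-3-methyl-1-(propan-2-yl)-3-(prop-2-en-1-yl)cyclopentan-1-ol | CC(C)[C@]1(O)CC[C@](C)(CC=C)[C@H]1CO | intermediate
18 | (1R,2R,5R)-2-hydroxy-5-methyl-2-(propan-2-yl)-5-(prop-2-en-1-yl)cyclopentane-1-carbaldehyde | CC(C)[C@]1(O)CC[C@](C)(CC=C)[C@H]1C=O | intermediate
19 | diisopinocampheylborinate of 20 at the C6 oxygen (borinate ester) | CC(C)[C@]1(O)CC[C@](C)(CC=C)[C@H]1[C@H](CC(C)=C)OB([C@@H]2C[C@@H]3C[C@H]([C@H]2C)C3(C)C)[C@@H]2C[C@@H]3C[C@H]([C@H]2C)C3(C)C | intermediate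
20 | (1R,2S,3R)-2-[(1S)-1-hydroxy-3-methylbut-3-en-1-yl]-3-methyl-1-(propan-2-yl)-3-(prop-2-en-1-yl)cyclopentan-1-ol | CC(C)[C@]1(O)CC[C@](C)(CC=C)[C@H]1[C@@H](O)CC(C)=C | intermediate
21 | (3R,3aS,4S,8aR)-6,8a-dimethyl-3-(propan-2-yl)-1,2,3,3a,4,5,8,8a-octahydroazulene-3,4-diol | CC(C)[C@]1(O)CC[C@]2(C)CC=C(C)C[C@H](O)[C@H]21 | intermediate
22 | (1R,4R,5S,6S,8R,9S)-8,9-epoxydaucane-4,6-diol (C1 to C10 numbering) | CC(C)[C@]1(O)CC[C@]2(C)C[C@@H]3O[C@]3(C)C[C@H](O)[C@H]21 | intermediate
23 | 4-(benzyloxy)benzoyl chloride | O=C(Cl)c1ccc(OCc2ccccc2)cc1 | starting material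
24 | (1R,4R,5S,6S,8R,9S)-8,9-epoxy-4-hydroxydaucan-6-yl 4-(benzyloxy)benzoate (C1 to C10 numbering) | CC(C)[C@]1(O)CC[C@]2(C)C[C@@H]3O[C@]3(C)C[C@H](OC(=O)c3ccc(OCc4ccccc4)cc3)[C@H]21 | intermediate
25 | (3R,3aS,4S,6S,7S,8aR)-3,6,7-trihydroxy-6,8a-dimethyl-3-(propan-2-yl)decahydroazulen-4-yl 4-(benzyloxy)benzoate | CC(C)[C@]1(O)CC[C@]2(C)C[C@H](O)[C@@](C)(O)C[C@H](OC(=O)c3ccc(OCc4ccccc4)cc3)[C@H]21 | intermediate
26 | (3R,3aS,4S,6S,7S,8aR)-3,6,7-trihydroxy-6,8a-dimethyl-3-(propan-2-yl)decahydroazulen-4-yl 4-hydroxybenzoate | CC(C)[C@]1(O)CC[C@]2(C)C[C@H](O)[C@@](C)(O)C[C@H](OC(=O)c3ccc(O)cc3)[C@H]21 | target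

**Step count**

Total: 21 steps. Longest linear sequence: 21 steps, from (S)-citronellol 1 to 26.

**Steps most likely to fail**

Step 6. The quaternary C1 next to C5 may slow chelation and hydride transfer, so the catalyst may discriminate poorly between the two C5 epimers, or reduction may outrun epimerisation; traces of HCl from the catalyst could also cleave the silyl ether. The fallback gives up catalyst control for substrate control, separation and recycling. It sets out from 8: NaBH4 in MeOH at −40 °C should reduce the ketone anti to the ester in both epimers and give two cis-hydroxy esters that are diastereomers and separable by chromatography, methyl (1R,2R,5S)-2-[2-[(tert-butyldimethylsilyl)oxy]ethyl]-5-hydroxy-2-methylcyclopentane-1-carboxylate F1 and methyl (1S,2R,5R)-2-[2-[(tert-butyldimethylsilyl)oxy]ethyl]-5-hydroxy-2-methylcyclopentane-1-carboxylate F2. F2 is returned to 8 by Dess–Martin oxidation, where C5 equilibrates again. F1 is reduced with LiAlH4 to (1S,2S,3R)-3-[2-[(tert-butyldimethylsilyl)oxy]ethyl]-2-(hydroxymethyl)-3-methylcyclopentan-1-ol F3, silylated with TBDPSCl and imidazole to (1S,2S,3R)-3-[2-[(tert-butyldimethylsilyl)oxy]ethyl]-2-[[(tert-butyldiphenylsilyl)oxy]methyl]-3-methylcyclopentan-1-ol F4, and oxidised with Dess–Martin periodinane. The carbinol configuration is lost in that oxidation, so the sequence comes back to the route at 12.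

Step 16. The aldehyde sits between two quaternary carbons, so the facial preference of the chiral borane may be opposed by the bias of the substrate; the free tertiary hydroxyl may also consume reagent, and the β-hydroxy aldehyde may cleave by retro-aldol reaction. The fallback sets C6 by intramolecular hydride delivery in the bicycle. It sets out from 18: 2-methylallylmagnesium chloride in THF at −78 °C adds without control, giving 20 together with its C6 epimer (1R,2S,3R)-2-[(1R)-1-hydroxy-3-methylbut-3-en-1-yl]-3-methyl-1-(propan-2-yl)-3-(prop-2-en-1-yl)cyclopentan-1-ol F5. Ring-closing metathesis of the mixture under the conditions of step 17 gives 21 and (3R,3aS,4R,8aR)-6,8a-dimethyl-3-(propan-2-yl)-1,2,3,3a,4,5,8,8a-octahydroazulene-3,4-diol F6. Dess–Martin oxidation converges both on (3R,3aR,8aR)-3-hydroxy-6,8a-dimethyl-3-(propan-2-yl)-2,3,3a,5,8,8a-hexahydroazulen-4(1H)-one F7. Evans–Saksena reduction with Me4NBH(OAc)3 in AcOH/MeCN at −20 °C should then deliver hydride from the boron bound to the C4 oxygen to the ketone face on which that oxygen lies, so the C6 hydroxyl ends on the opposite face as required. The sequence comes back to the route at 21.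

Step 20. The C4 hydroxyl lies on the face from which C8 must be attacked and may capture the developing cationic centre transannularly to give a 4,8-ether; elimination to an allylic alcohol or a hydride shift to a C9 ketone may also compete with hydration. The fallback masks that hydroxyl before the epoxide is opened. It sets out from 24: TESOTf and 2,6-lutidine in CH2Cl2 at −78 °C should give (1R,4R,5S,6S,8R,9S)-8,9-epoxy-4-[(triethylsilyl)oxy]daucan-6-yl 4-(benzyloxy)benzoate F8. Hydrolysis with catalytic HClO4 in THF/H2O at 0 °C then gives (3R,3aS,4S,6S,7S,8aR)-6,7-dihydroxy-6,8a-dimethyl-3-(propan-2-yl)-3-[(triethylsilyl)oxy]decahydroazulen-4-yl 4-(benzyloxy)benzoate F9, and HF·pyridine in THF removes the silyl group. The sequence comes back to the route at 25.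

Further compounds
F1 | step 6 | methyl (1R,2R,5S)-2-[2-[(tert-butyldimethylsilyl)oxy]ethyl]-5-hydroxy-2-methylcyclopentane-1-carboxylate | COC(=O)[C@H]1[C@@H](O)CC[C@]1(C)CCO[Si](C)(C)C(C)(C)C
F2 | step 6 | methyl (1S,2R,5R)-2-[2-[(tert-butyldimethylsilyl)oxy]ethyl]-5-hydroxy-2-methylcyclopentane-1-carboxylate | COC(=O)[C@@H]1[C@H](O)CC[C@]1(C)CCO[Si](C)(C)C(C)(C)C
F3 | step 6 | (1S,2S,3R)-3-[2-[(tert-butyldimethylsilyl)oxy]ethyl]-2-(hydroxymethyl)-3-methylcyclopentan-1-ol | OC[C@H]1[C@@H](O)CC[C@]1(C)CCO[Si](C)(C)C(C)(C)C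
F4 | step 6 | (1S,2S,3R)-3-[2-[(tert-butyldimethylsilyl)oxy]ethyl]-2-[[(tert-butyldiphenylsilyl)oxy]methyl]-3-methylcyclopentan-1-ol | CC(C)(C)[Si](c1ccccc1)(c1ccccc1)OC[C@H]1[C@@H](O)CC[C@]1(C)CCO[Si](C)(C)C(C)(C)C
F5 | step 16 | (1R,2S,3R)-2-[(1R)-1-hydroxy-3-methylbut-3-en-1-yl]-3-methyl-1-(propan-2-yl)-3-(prop-2-en-1-yl)cyclopentan-1-ol | CC(C)[C@]1(O)CC[C@](C)(CC=C)[C@H]1[C@H](O)CC(C)=C
F6 | step 16 | (3R,3aS,4R,8aR)-6,8a-dimethyl-3-(propan-2-yl)-1,2,3,3a,4,5,8,8a-octahydroazulene-3,4-diol | CC(C)[C@]1(O)CC[C@]2(C)CC=C(C)C[C@@H](O)[C@H]21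
F7 | step 16 | (3R,3aR,8aR)-3-hydroxy-6,8a-dimethyl-3-(propan-2-yl)-2,3,3a,5,8,8a-hexahydroazulen-4(1H)-one | CC(C)[C@]1(O)CC[C@]2(C)CC=C(C)CC(=O)[C@H]21
F8 | step 20 | (1R,4R,5S,6S,8R,9S)-8,9-epoxy-4-[(triethylsilyl)oxy]daucan-6-yl 4-(benzyloxy)benzoate | CC(C)[C@]1(O[Si](CC)(CC)CC)CC[C@]2(C)C[C@@H]3O[C@]3(C)C[C@H](OC(=O)c3ccc(OCc4ccccc4)cc3)[C@H]21
F9 | step 20 | (3R,3aS,4S,6S,7S,8aR)-6,7-dihydroxy-6,8a-dimethyl-3-(propan-2-yl)-3-[(triethylsilyl)oxy]decahydroazulen-4-yl 4-(benzyloxy)benzoate | CC(C)[C@]1(O[Si](CC)(CC)CC)CC[C@]2(C)C[C@H](O)[C@@](C)(O)C[C@H](OC(=O)c3ccc(OCc4ccccc4)cc3)[C@H]21
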